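Ring B (C1, C2, C3, C4, C4a, C8a) is opened at C3–C4 and C1–C2. This exposes its trans-2,3-dimethyl unit, C2 and C3 with their methyl groups, as the four carbons of twofold-symmetric (2S,3S)-butane-2,3-diol, and the two benzylic carbons C1 and C4, ortho to each other on ring A, as carbanions. In the key step a 2-aryl-1,3-dithiane (C1 as masked acyl anion) opens the diol cyclic sulfate; the doubly benzylic C4 of the resulting alkyl sulfate is then lithiated and closes ring B by displacing sulfate at C3. Two inversions deliver C2 and C3, the closure sets C4, and all three stereocentres arise in one flask.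

Key step: step 5

Remark: atoms are numbered as in 1-tetralone (C1 carbonyl carbon, C2 and C3 methyl-bearing, C4 aryl-bearing, C4a and C8a ring fusion); ring A is the phenolic arene, ring B the cyclohexanone ring, ring C the dimethoxyphenyl group; compounds 1, 3 and 7 are taken as commercial.

Step 1
Reactants: 1 2-bromo-5-hydroxy-4-methoxybenzaldehyde
Product: 2 2-bromo-4-methoxy-5-(propan-2-yloxy)benzaldehyde
Conditions: 2-bromopropane, K2CO3, DMF, 60 °C
Reagents that add atoms: 2-bromopropane, CC(C)Br
Why: Williamson ether synthesis masks the acidic phenol as an isopropyl ether, which should survive the organozinc and organolithium steps and can later be cleaved by BCl3 without loss of the methyl ethers.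

Step 2
Reactants: 2 2-bromo-4-methoxy-5-(propan-2-yloxy)benzaldehyde; 3 4-(chloromethyl)-1,2-dimethoxybenzene
Product: 5 2-(3,4-dimethoxybenzyl)-4-methoxy-5-(propan-2-yloxy)benzaldehyde, via (3,4-dimethoxybenzyl)zinc chloride 4 (not isolated)
Conditions: 3, Zn dust, LiCl, THF, 25 °C; then 2, Pd(OAc)2 (2 mol %), SPhos (4 mol %), THF, 25 to 50 °C
Reagents that add atoms: none
Why: Negishi coupling of the benzylic zinc reagent with the aryl bromide, which the ortho formyl group activates for oxidative addition, should outrun addition to the aldehyde and places C4 with ring C on ring A.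

Step 3
Reactants: 5 2-(3,4-dimethoxybenzyl)-4-methoxy-5-(propan-2-yloxy)benzaldehyde
Product: 6 2-[2-(3,4-dimethoxybenzyl)-4-methoxy-5-(propan-2-yloxy)phenyl]-1,3-dithiane
Conditions: propane-1,3-dithiol, BF3·OEt2 (20 mol %), CH2Cl2, −20 to 0 °C
Reagents that add atoms: propane-1,3-dithiol, SCCCS
Why: Lewis acid-catalysed dithioacetalisation turns the aldehyde carbon (future C1) into a Corey–Seebach acyl anion equivalent; at low temperature the thiol should trap the activated aldehyde faster than ring C can attack it in a cyclodehydration.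

Step 4
Reactants: 7 (2S,3S)-butane-2,3-diol
Product: 9 (4S,5S)-4,5-dimethyl-1,3,2-dioxathiolane 2,2-dioxide, via cyclic sulfite 8 (not isolated)
Conditions: SOCl2, CH2Cl2, 0 °C to reflux; then RuCl3·3H2O (1 mol %), NaIO4, MeCN/H2O, 0 °C
Reagents that add atoms: thionyl chloride, O=S(Cl)Cl; sodium periodate, [Na+].[O-]I(=O)(=O)=O
Why: cyclic sulfite formation and ruthenium-catalysed oxidation at sulfur activate both C–O bonds of the diol without touching either carbon, so the (S,S) configuration is retained.

Step 5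
Reactants: 6 2-[2-(3,4-dimethoxybenzyl)-4-methoxy-5-(propan-2-yloxy)phenyl]-1,3-dithiane; 9 (4S,5S)-4,5-dimethyl-1,3,2-dioxathiolane 2,2-dioxide
Product: 13 (2'R,3'S,4'R)-4'-(3,4-dimethoxyphenyl)-6'-methoxy-2',3'-dimethyl-7'-(propan-2-yloxy)-3',4'-dihydro-2'H-spiro[1,3-dithiane-2,1'-naphthalene], via 2-lithio-1,3-dithiane 10 (not isolated), via lithium alkyl sulfate 11 (not isolated), via C4-lithiated alkyl sulfate 12 (not isolated)
Conditions: n-BuLi (1.05 equiv), THF, −78 to −20 °C; 9, −78 to 0 °C; then s-BuLi (1.2 equiv), TMEDA, −78 to 25 °C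
Reagents that add atoms: none
Why: n-BuLi removes the dithiane C–H (more acidic and kinetically faster than the diarylmethane C–H), and carbanion 10 opens cyclic sulfate 9 with inversion to give 11 (C1–C2 bond; either carbon of the twofold-symmetric electrophile gives the same product). s-BuLi/TMEDA then lithiates the doubly benzylic C4–H, and the diarylmethyl carbanion 12 displaces the secondary sulfate at C3 with inversion in a 6-exo-tet closure of ring B, which forms the C3–C4 bond. The closest known reaction type is the one-flask double alkylation of carbanions and phosphides with enantiopure diol cyclic sulfates (cyclopropanes from malonates, phospholanes from primary phosphines, annulated cyclopentadienes), applied here to a 1,4-dicarbanion equivalent. C2 and C3 come from the diol by one inversion each, which turns (4S,5S)-9 into the trans-2,3-dimethyl unit of the required absolute configuration. C4 is set in the closure: the planar benzylic anion keeps ring C anti to the dithiane-bearing substituent on C8a, and the chain folds with both methyl groups pseudo-equatorial, which places ring C trans to the C3 methyl. The step needs substitution to win over elimination and over attack of the alkyllithium at sulfur; the soft stabilised carbanion, the six-membered transition state and the lack of an acidic hydrogen next to C3 should favour this.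

Step 6
Reactants: 13 (2'R,3'S,4'R)-4'-(3,4-dimethoxyphenyl)-6'-methoxy-2',3'-dimethyl-7'-(propan-2-yloxy)-3',4'-dihydro-2'H-spiro[1,3-dithiane-2,1'-naphthalene]
Product: 14 (2R,3S,4R)-4-(3,4-dimethoxyphenyl)-6-methoxy-2,3-dimethyl-7-(propan-2-yloxy)-3,4-dihydronaphthalen-1(2H)-one
Conditions: MeI, CaCO3, MeCN/H2O (9:1), 45 °C
Reagents that add atoms: water, O
Why: alkylative dithiane hydrolysis (S-methylation, then capture by water of the thionium ion that the para methoxy group of ring A stabilises) should unveil the C1 ketone under buffered conditions; C2 is already in the more stable trans arrangement, so any enolisation is self-correcting.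

Step 7
Reactants: 14 (2R,3S,4R)-4-(3,4-dimethoxyphenyl)-6-methoxy-2,3-dimethyl-7-(propan-2-yloxy)-3,4-dihydronaphthalen-1(2H)-one
Product: 15 epischisandrone, (2R,3S,4R)-4-(3,4-dimethoxyphenyl)-7-hydroxy-6-methoxy-2,3-dimethyl-3,4-dihydronaphthalen-1(2H)-one
Conditions: BCl3, CH2Cl2, −78 to 0 °C; then H2O
Reagents that add atoms: none
Why: BCl3 cleaves the secondary isopropyl aryl ether much faster than the methyl ethers, which should free the C7 phenol without affecting any stereocentre.

Compound list
1 | 2-bromo-5-hydroxy-4-methoxybenzaldehyde | COc1cc(Br)c(C=O)cc1O | starting material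
2 | 2-bromo-4-methoxy-5-(propan-2-yloxy)benzaldehyde | COc1cc(Br)c(C=O)cc1OC(C)C | intermediate
3 | 4-(chloromethyl)-1,2-dimethoxybenzene | COc1ccc(CCl)cc1OC | starting material
4 | (3,4-dimethoxybenzyl)zinc chloride | COc1ccc(C[Zn]Cl)cc1OC | intermediate
5 | 2-(3,4-dimethoxybenzyl)-4-methoxy-5-(propan-2-yloxy)benzaldehyde | COc1cc(Cc2ccc(OC)c(OC)c2)c(C=O)cc1OC(C)C | intermediate
6 | 2-[2-(3,4-dimethoxybenzyl)-4-methoxy-5-(propan-2-yloxy)phenyl]-1,3-dithiane | COc1cc(Cc2ccc(OC)c(OC)c2)c(cc1OC(C)C)C1SCCCS1 | intermediate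
7 | (2S,3S)-butane-2,3-diol | C[C@H](O)[C@H](C)O | starting material
8 | (4S,5S)-4,5-dimethyl-1,3,2-dioxathiolane 2-oxide | C[C@@H]1OS(=O)O[C@H]1C | intermediate
9 | (4S,5S)-4,5-dimethyl-1,3,2-dioxathiolane 2,2-dioxide | C[C@@H]1OS(=O)(=O)O[C@H]1C | intermediate
10 | 2-lithio derivative of 6 | COc1cc(Cc2ccc(OC)c(OC)c2)c(cc1OC(C)C)C1([Li])SCCCS1 | intermediate
11 | lithium (2S,3R)-3-{2-[2-(3,4-dimethoxybenzyl)-4-methoxy-5-(propan-2-yloxy)phenyl]-1,3-dithian-2-yl}butan-2-yl sulfate | COc1cc(Cc2ccc(OC)c(OC)c2)c(cc1OC(C)C)C1(SCCCS1)[C@H](C)[C@H](C)OS(=O)(=O)[O-].[Li+] | intermediate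
12 | 11 lithiated at the diarylmethyl carbon (C4) | COc1cc(C([Li])c2ccc(OC)c(OC)c2)c(cc1OC(C)C)C1(SCCCS1)[C@H](C)[C@H](C)OS(=O)(=O)[O-].[Li+] | intermediate
13 | (2'R,3'S,4'R)-4'-(3,4-dimethoxyphenyl)-6'-methoxy-2',3'-dimethyl-7'-(propan-2-yloxy)-3',4'-dihydro-2'H-spiro[1,3-dithiane-2,1'-naphthalene] | COc1cc2c(cc1OC(C)C)C1(SCCCS1)[C@H](C)[C@@H](C)[C@@H]2c1ccc(OC)c(OC)c1 | intermediate
14 | (2R,3S,4R)-4-(3,4-dimethoxyphenyl)-6-methoxy-2,3-dimethyl-7-(propan-2-yloxy)-3,4-dihydronaphthalen-1(2H)-one | COc1cc2c(cc1OC(C)C)C(=O)[C@H](C)[C@@H](C)[C@@H]2c1ccc(OC)c(OC)c1 | intermediate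
15 | epischisandrone, (2R,3S,4R)-4-(3,4-dimethoxyphenyl)-7-hydroxy-6-methoxy-2,3-dimethyl-3,4-dihydronaphthalen-1(2H)-one | COc1cc2c(cc1O)C(=O)[C@H](C)[C@@H](C)[C@@H]2c1ccc(OC)c(OC)c1 | target

Total step count: 7. Longest linear sequence: 6 steps (steps 1, 2, 3, 5, 6, 7 from compound 1); step 4 is a side branch.

Steps most likely to fail

Step 5. The hindered tertiary dithianyl carbanion may act as a base instead of opening the secondary cyclic sulfate, or the anionic sulfate may resist displacement so that elimination or attack of the alkyllithium at sulfur takes over. The fallback sets out from 6 and comes back at 13; it separates the two bond formations and uses a neutral leaving group. Lithiated 6 (n-BuLi, THF, −78 °C) should open (2S,3S)-2,3-dimethyloxirane (DMPU, −78 to 25 °C) with inversion to give (2S,3R)-3-{2-[2-(3,4-dimethoxybenzyl)-4-methoxy-5-(propan-2-yloxy)phenyl]-1,3-dithian-2-yl}butan-2-ol F1. Mesylation (MsCl, Et3N, CH2Cl2, 0 °C) should give (2S,3R)-3-{2-[2-(3,4-dimethoxybenzyl)-4-methoxy-5-(propan-2-yloxy)phenyl]-1,3-dithian-2-yl}butan-2-yl methanesulfonate F2. Lithium 2,2,6,6-tetramethylpiperidide (THF, −78 to 0 °C) should then deprotonate C4 and effect the same 6-exo-tet closure with inversion at C3 to reach 13.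

Step 2. Wurtz-type homocoupling during zinc insertion into the electron-rich benzylic chloride, or addition of the benzylic zinc reagent to the formyl group, may consume the partners. The fallback sets out from 2 and comes back at 5 with the polarity of the coupling reversed. Miyaura borylation of 2 (bis(pinacolato)diboron, Pd(dppf)Cl2, KOAc, dioxane, 80 °C) should give 4-methoxy-5-(propan-2-yloxy)-2-(4,4,5,5-tetramethyl-1,3,2-dioxaborolan-2-yl)benzaldehyde F3. Suzuki–Miyaura coupling of this boronate with benzylic chloride 3 (Pd(PPh3)4, K2CO3, DME/H2O, 80 °C) should give 5.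

Step 6. S-methylation of the congested spiro dithiane may stall, so that hydrolysis does not go to completion. The fallback sets out from 13 and comes back at 14 and activates sulfur by oxidation instead of alkylation. NaIO4 (MeOH/H2O, 0 °C) should give the monosulfoxide (2'R,3'S,4'R)-4'-(3,4-dimethoxyphenyl)-6'-methoxy-2',3'-dimethyl-7'-(propan-2-yloxy)-3',4'-dihydro-2'H-spiro[1,3-dithiane-2,1'-naphthalene] 1-oxide F4 (mixture of sulfoxide diastereomers). Acid hydrolysis of the sulfoxide (2 M HCl, THF, 25 °C) should then release ketone 14.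

Further compounds
F1 | step 5 | (2S,3R)-3-{2-[2-(3,4-dimethoxybenzyl)-4-methoxy-5-(propan-2-yloxy)phenyl]-1,3-dithian-2-yl}butan-2-ol | COc1cc(Cc2ccc(OC)c(OC)c2)c(cc1OC(C)C)C1(SCCCS1)[C@H](C)[C@H](C)O
F2 | step 5 | (2S,3R)-3-{2-[2-(3,4-dimethoxybenzyl)-4-methoxy-5-(propan-2-yloxy)phenyl]-1,3-dithian-2-yl}butan-2-yl methanesulfonate | COc1cc(Cc2ccc(OC)c(OC)c2)c(cc1OC(C)C)C1(SCCCS1)[C@H](C)[C@H](C)OS(C)(=O)=O
F3 | step 2 | 4-methoxy-5-(propan-2-yloxy)-2-(4,4,5,5-tetramethyl-1,3,2-dioxaborolan-2-yl)benzaldehyde | COc1cc(B2OC(C)(C)C(C)(C)O2)c(C=O)cc1OC(C)C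
F4 | step 6 | (2'R,3'S,4'R)-4'-(3,4-dimethoxyphenyl)-6'-methoxy-2',3'-dimethyl-7'-(propan-2-yloxy)-3',4'-dihydro-2'H-spiro[1,3-dithiane-2,1'-naphthalene] 1-oxide | COc1cc2c(cc1OC(C)C)C1(SCCCS1=O)[C@H](C)[C@@H](C)[C@@H]2c1ccc(OC)c(OC)c1
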